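How much target stands in the flask at the end of the run, and which doubling buys more of it?

    dissolved gas + target → over-reaction product (k1 = 1.12 M⁻¹ s⁻¹)
    starting material + dissolved gas → target (k2 = 30.9 M⁻¹ s⁻¹)
    gas phase ⇌ dissolved gas, rate k3*(csat - [dissolved gas]) (k3 = 0.308 s⁻¹, csat = 4.1 mM)
    starting material → side product (k4 = 0.103 s⁻¹)
    dissolved gas ⇌ dormant form (K5 = 8.94, k5 = 0.00913 s⁻¹)

starting material 0.10 M; gas phase 4.1 mM (held); time 2.0 min

- at the start none of the gas is dissolved
- run time (flask): 2.0 min

1. how much target there is at 2.0 min, in percent of the starting material charged
2. the change that raises the amount of target at 2.0 min, in percent of the starting material charged most ("none" if none brings more than 2 percentage points) (alpha / delta / none)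
3. amount of target at 2.0 min, in percent of the starting material charged, after alpha

Watch the dissolved gas. The two routes out of the starting material run equal when the dissolved gas stands at the side step's constant over the forming step's constant, a break-even level of 3.33 mM, and below that level side product takes the larger share.

In the first seconds you have nothing dissolved, and transfer delivers at most 1.26 mM s⁻¹, while the starting material falls to side product at 10.3 mM s⁻¹, faster. Gas that arrives meets a pseudo-first-order pull from the starting material of 3.09 s⁻¹, ten times the transfer coefficient. So its half-life by the forming step, with the starting material as charged, is about 0.22 s, and at that charge I put it at a steady 0.372 mM, less than break-even. I drop the dormant form here, since its forward constant is far smaller than the transfer coefficient.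

As the starting material falls, my steady gas level climbs, yet in this reckoning it passes break-even only at 2.29 mM of starting material, so nearly all of the charge is reckoned to react with the gas below that level. Summing the shares along that fall gives the gas-route amount: supply over the side step's constant, times the logarithm of one plus the pull at charge divided by the transfer coefficient and by one plus saturation over break-even. That is 20.9 mM.

After 4 half-lives of the starting material by the side step alone, 0.11 min each, I count the forming as over. For the remaining time I take the gas at 4.1 mM and let it attack the target, which in this estimate leaves 65.2 % of it. My figure is 13.6 %. By the same reckoning alpha gives 18.8 %, and delta gives 14.2 %, so I choose alpha.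

The forecast says 12.5 %, alpha and 17.5 %, on the ground that “over-reaction eats target”.

The flask gives 12.7 %, and alpha adds 4.6 percentage points to reach 17.3 %, against 0.42 points for delta. The loss of gas to the dormant form, which I dropped, makes no difference to the target. In this flask at 2.00 min, target and over-reaction product together hold 19.3 % of the charge, against a gas-route amount of 20.9 %. For the neighbour charged with 0.025 M, the gas-route amount comes to 37.0 % of its charge, and that neighbour ended with 32.2 % in those two products.

The rate constants stand for no real mixture; the result is computed.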